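The upper carbocycle (C4a–C5–C6–C7–C8–C8a) is disconnected at C8–C7 and C4a–C8a. The feature exploited is that C8 (OMe, C6′-aryl) and C8a (O–C5′) are C3 and C2 of a 3-methoxybenzofuran-2(3H)-one fused to the lower A′ ring. C7–C6–C5–C4a is an acylketene acetal, acceptor at C7 and donor at C4a. In one flask, a catalyst-controlled vinylic substitution creates the C8 quaternary centre and leaves the C7 methoxy enone. A Dieckmann-type closure on the lactone carbonyl then completes the ring and releases the C5′ phenol. The precursors are the TBS-protected trans-flavanol lactone and an (S)-configured TES-oxy dimethoxy enone.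

Key step: step 11

Numbering: flavan numbering throughout; the upper half is unprimed (O1, C2 to C8a) and the lower half is primed.
Assumption: the sense of induction of the chiral Ru–NHC catalyst (step 2) and of the chiral ammonium salt (step 11) has to be matched to the 2′S and 8S series by experiment; both antipodes or pseudoenantiomers of each are available.

Step 1
Reactants: 1 wogonin
Product: 3 5-benzyloxy-7,8-dimethoxyflavone, via 7-O-methylwogonin 2 (not isolated)
Conditions: MeI (1.05 equiv), K2CO3 (3 equiv), DMF, rt; then BnBr (1.5 equiv), 70 °C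
Reagents that add atoms: iodomethane CI; benzyl bromide BrCc1ccccc1
Why: Sequential Williamson etherification, in which the acidic 7-OH reacts at room temperature while the 5-OH, hydrogen-bonded to the C4 carbonyl, is alkylated only on heating with the second halide.

Step 2
Reactants: 3 5-benzyloxy-7,8-dimethoxyflavone
Product: 5 (2S,4S)-5-benzyloxy-7,8-dimethoxyflavan-4-ol (2,4-cis), via flavanone 4 (not isolated)
Conditions: [Ru(cod)(2-methylallyl)2] (5 mol %), chiral SINpEt·HBF4 (10 mol %), KOtBu (15 mol %), H2 (120 bar), toluene–hexane, rt; then NaBH4, MeOH–THF, 0 °C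
Reagents that add atoms: none
Why: Ru–NHC-catalysed asymmetric hydrogenation of flavones sets C2′ by catalyst control at the C2=C3 bond, and hydride (Ru–H, or NaBH4 for any remaining 4) then attacks the ketone of the 2-equatorial-phenyl half-chair axially, which gives the 2,4-cis alcohol.

Step 3
Reactants: 5 (2S,4S)-5-benzyloxy-7,8-dimethoxyflavan-4-ol
Product: 7 (2S,4R)-5-benzyloxy-7,8-dimethoxyflavan-4-ol (2,4-trans), via 4-nitrobenzoate 6 (not isolated)
Conditions: 4-O2NC6H4CO2H, PPh3, DIAD, THF, −20 to 0 °C; solvent swap; K2CO3 (cat.), MeOH–THF, 0 °C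
Reagents that add atoms: 4-nitrobenzoic acid O=C(O)c1ccc(cc1)[N+](=O)[O-]
Why: Mitsunobu inversion, the established way from cis- to trans-flavan-4-ols, sets 4′R by backside displacement of the oxyphosphonium group, and cold carbonate methanolysis cleaves only the acyl–oxygen bond, so the new C4′–O bond is kept.

Step 4
Reactants: 7 (2S,4R)-5-benzyloxy-7,8-dimethoxyflavan-4-ol
Product: 8 (2S,4R)-5-benzyloxy-4-(tert-butyldimethylsilyloxy)-7,8-dimethoxyflavan
Conditions: TBSCl, imidazole, DMAP (cat.), DMF, rt to 35 °C
Reagents that add atoms: tert-butyldimethylsilyl chloride CC(C)(C)[Si](C)(C)Cl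
Why: Standard base-mediated O-silylation avoids acid at the ionisable C4′ position and installs a group whose silyloxide is a poor nucleofuge, which matters once the neighbouring phenol is free.

Step 5
Reactants: 8 (2S,4R)-5-benzyloxy-4-(tert-butyldimethylsilyloxy)-7,8-dimethoxyflavan
Product: 9 (2S,4R)-4-(tert-butyldimethylsilyloxy)-7,8-dimethoxyflavan-5-ol
Conditions: H2 (1 atm), 10% Pd/C, NaHCO3 (solid), EtOAc, rt
Reagents that add atoms: none
Why: Hydrogenolysis of an aryl benzyl ether is fast under neutral buffered conditions in EtOAc, where benzylic silyl ethers and the flavan C2′–O bond are routinely retained.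

Step 6
Reactants: 9 (2S,4R)-4-(tert-butyldimethylsilyloxy)-7,8-dimethoxyflavan-5-ol; 10 glyoxylic acid
Product: 12 3-hydroxybenzofuran-2(3H)-one fused at C5′–C6′ of the protected flavanol (C3 epimers), via hydroxy acid 11 (not isolated)
Conditions: 10 (monohydrate, 1.5 equiv), NaOH (2.6 equiv), H2O–THF, 0 °C to rt; NaH2PO4 to pH 5, extraction; EDC·HCl, CH2Cl2, 0 °C
Reagents that add atoms: none
Why: The phenolate–glyoxylate hydroxyalkylation (mandelic acid condensation) can strike only C6′, the single free ring position, which is activated by three oxygen donors, and carbodiimide dehydration closes the five-membered aryl lactone without acid; the new carbinol centre is left as a mixture because step 11 planarises it.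

Step 7
Reactants: 12 3-hydroxybenzofuranone of the lower flavanol
Product: 13 3-methoxybenzofuran-2(3H)-one of the lower flavanol (C3 epimers)
Conditions: MeOTf (3 equiv), 2,6-di-tert-butyl-4-methylpyridine (4 equiv), CH2Cl2, rt
Reagents that add atoms: methyl trifluoromethanesulfonate COS(=O)(=O)C(F)(F)F
Why: O-Methylation with methyl triflate and a hindered pyridine is the standard method for base-sensitive alcohols, and this base is too weak to enolise the lactone, so neither C-methylation nor oxidation of an enediol can compete.

Step 8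
Reactants: 14 5-oxo-5-phenylpentanoic acid
Product: 16 (S)-6-phenyltetrahydro-2H-pyran-2-one, via hydroxy acid 15 (not isolated)
Conditions: RuCl[(S,S)-TsDPEN](p-cymene) (0.5 mol %), HCO2H–Et3N (5:2), 30 °C; 1 M HCl work-up; p-TsOH (cat.), toluene, rt
Reagents that add atoms: none
Why: Noyori asymmetric transfer hydrogenation of an aryl alkyl ketone with the (S,S)-catalyst gives the (S)-benzylic alcohol (C2 of the target), and lactonisation forms only the acyl–oxygen bond, so this centre is retained in a form that is easy to purify.

Step 9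
Reactants: 16 (S)-6-phenyltetrahydro-2H-pyran-2-one
Product: 18 triethylsilyl (S)-5-phenyl-5-(triethylsilyloxy)pentanoate, via potassium carboxylate 17 (not isolated)
Conditions: KOH (1.0 equiv), MeOH–H2O, rt; evaporation, toluene azeotrope; TESCl (2.3 equiv), imidazole (4 equiv), DMF, 0 °C to rt
Reagents that add atoms: potassium hydroxide [K+].[OH-]; chlorotriethylsilane CC[Si](Cl)(CC)CC
Why: Saponification followed by exhaustive silylation of the dry carboxylate salt traps the open chain as silyl ether and silyl ester before it can relactonise.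

Step 10
Reactants: 18 triethylsilyl (S)-5-phenyl-5-(triethylsilyloxy)pentanoate; 19 1,1-dimethoxyethene
Product: 21 (S)-1,1-dimethoxy-7-phenyl-7-(triethylsilyloxy)hept-1-en-3-one, via acid chloride 20 (not isolated)
Conditions: (COCl)2 (1.05 equiv), DMF (cat.), CH2Cl2, 0 °C to rt, volatiles off under high vacuum; 19 (2.5 equiv), Et2O, 0 °C to reflux; filtration through basic alumina
Reagents that add atoms: none
Why: The Vilsmeier chloride converts a silyl ester into the acid chloride without releasing HCl, so the TES ether survives, and C-acylation of the ketene acetal followed by proton loss gives the acylketene acetal, with the excess of 19 acting as a neutral HCl trap in place of an amine that would generate a ketene.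

Step 11
Reactants: 13 3-methoxybenzofuran-2(3H)-one of the lower flavanol; 21 (S)-1,1-dimethoxy-7-phenyl-7-(triethylsilyloxy)hept-1-en-3-one
Product: 23 enolised 2-alkyl-6-aryl-5,6-dimethoxycyclohex-4-ene-1,3-dione with free C5′ phenol (C8 configured as in the target), via vinylic substitution adduct 22 (not isolated)
Conditions: 21 (1.3 equiv), N-(9-anthracenylmethyl)-O-allylcinchonidinium bromide or its cinchoninium pseudoenantiomer (10 mol %), Cs2CO3 (1.5 equiv), toluene, Ar, −20 °C to rt; then KOtBu (3.5 equiv), THF, −40 to 0 °C; AcOH quench at −40 °C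
Reagents that add atoms: none
Why: Proposed new method: solid carbonate removes only the C8–H of 13 (the anion is an aromatic 2-oxidobenzofuran, far more stabilised than any carbanion from 21), its ion pair with the chiral ammonium cation adds to C7, the one electrophilic alkene carbon of the push–pull enone, and E1cB loss of methoxide from the C5 enolate gives 22 with the C7 methoxy enone already in place; the closest known reactions are phase-transfer-catalysed enantioselective vinylic substitutions of β-halo enones by cyclic β-dicarbonyl donors and catalytic asymmetric Michael additions of 3-substituted benzofuranones, neither of which has been run on an acylketene acetal. KOtBu then deprotonates C4a, the sole enolisable position of 22, and a 6-(enolendo)-exo-trig Dieckmann-type attack on the C8a lactone carbonyl closes the carbocycle, expels the C5′ aryloxide and ends irreversibly in the dione enolate. The single new stereocentre, C8, is fixed in the first C–C bond formation by the enolate face that the cation leaves open; the existing centres lie too many bonds away to bias it, but they make the C8 epimers diastereomers, so a minor epimer can be removed by chromatography of 23. The geometry of the C6=C7 bond in 22 need not be controlled, because the liberated methanol becomes KOMe, whose reversible addition at C7 scrambles E and Z while ring closure drains the isomer that holds C5 on the side of C8. If that methoxide opens the lactone of 22, the resulting methyl ester carries the same C8a carbonyl and closes to the same product, whereas unreacted 13 is shielded as its enolate. The C4′ silyloxide is too poor a leaving group for the released phenoxide to collapse to an o-quinone methide.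

Step 12
Reactants: 23 enolised cyclohexenedione
Product: 24 C4a-phenylselanyl-1,3-dione (C4a epimers)
Conditions: PhSeCl (1.05 equiv), pyridine (2 equiv), CH2Cl2, −40 to 0 °C; cold aqueous NaHCO3 wash, used promptly
Reagents that add atoms: benzeneselenenyl chloride Cl[Se]c1ccccc1
Why: α-Selenenylation of an enolised β-dicarbonyl compound with PhSeCl–pyridine goes to C4a, the only carbon that carries the enolate charge, the fully substituted aryl ring offers no site for attack, and the C4a configuration is irrelevant because step 14 erases it.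

Step 13
Reactants: 24 C4a-phenylselanyl-1,3-dione
Product: 26 C4a-phenylselanyl double ketal (pyran and dihydrofuran rings closed at C8a), via carbinol 25 (not isolated)
Conditions: HF·pyridine, excess pyridine, THF, 0 °C; NaHCO3 work-up; PPTS (0.2 equiv), 3 Å MS, CH2Cl2, rt
Reagents that add atoms: none
Why: Buffered HF removes the TES ether in preference to the hindered TBS ether, and the C2 carbinol and C5′ phenol then condense with the non-enolisable C8a ketone by acid-catalysed intramolecular ketalisation of the spiroketal type; C8a is set by C8 because the five-membered O-ring can only be cis-fused, which leaves the opposite face to O1, and closing the pyran first removes any E/Z question for the later alkene and masks the oxidisable phenol.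

Step 14
Reactants: 26 C4a-phenylselanyl double ketal
Product: 28 4′-O-TBS-6″-demethoxyneocalycopterone, via selenoxide 27 (not isolated)
Conditions: mCPBA (1.05 equiv), CH2Cl2, −78 °C; pyridine, warm to rt
Reagents that add atoms: none
Why: Selenoxide syn-elimination can run only toward C4, since C5 and C8a carry no hydrogen, so the C4=C4a alkene forms inside the pyran ring, and selenium is oxidised at −78 °C much faster than any other group present.

Step 15
Reactants: 28 4′-O-TBS-6″-demethoxyneocalycopterone
Product: 29 6″-demethoxyneocalycopterone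
Conditions: TBAF–AcOH (1:1, 3 equiv), THF, 0 °C to rt
Reagents that add atoms: none
Why: Fluoride desilylation buffered with acetic acid is nearly neutral, which protects both the acid-labile C4′ carbinol and the base-sensitive dienone ketal, and it breaks only the O–Si bond, so 4′R is retained.

Compound list
1 | wogonin (5,7-dihydroxy-8-methoxyflavone) | COc1c(O)cc(O)c2c1oc(cc2=O)-c1ccccc1 | starting material
2 | 7-O-methylwogonin (5-hydroxy-7,8-dimethoxyflavone), not isolated | COc1c(OC)cc(O)c2c1oc(cc2=O)-c1ccccc1 | intermediate
3 | 5-benzyloxy-7,8-dimethoxyflavone | COc1c(OC)cc(OCc3ccccc3)c2c1oc(cc2=O)-c1ccccc1 | intermediate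
4 | (2S)-5-benzyloxy-7,8-dimethoxyflavanone, not isolated | COc1c(OC)cc(OCc3ccccc3)c2c1O[C@H](c1ccccc1)CC2=O | intermediate
5 | (2S,4S)-5-benzyloxy-7,8-dimethoxyflavan-4-ol (2,4-cis) | COc1c(OC)cc(OCc3ccccc3)c2c1O[C@H](c1ccccc1)C[C@@H]2O | intermediate
6 | (2S,4R)-5-benzyloxy-7,8-dimethoxyflavan-4-yl 4-nitrobenzoate (2,4-trans), not isolated | COc1c(OC)cc(OCc3ccccc3)c2c1O[C@H](c1ccccc1)C[C@H]2OC(=O)c1ccc(cc1)[N+](=O)[O-] | intermediate
7 | (2S,4R)-5-benzyloxy-7,8-dimethoxyflavan-4-ol (2,4-trans) | COc1c(OC)cc(OCc3ccccc3)c2c1O[C@H](c1ccccc1)C[C@H]2O | intermediate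
8 | (2S,4R)-5-benzyloxy-4-(tert-butyldimethylsilyloxy)-7,8-dimethoxyflavan | COc1c(OC)cc(OCc3ccccc3)c2c1O[C@H](c1ccccc1)C[C@H]2O[Si](C)(C)C(C)(C)C | intermediate
9 | (2S,4R)-4-(tert-butyldimethylsilyloxy)-7,8-dimethoxyflavan-5-ol | COc1c(OC)cc(O)c2c1O[C@H](c1ccccc1)C[C@H]2O[Si](C)(C)C(C)(C)C | intermediate
10 | glyoxylic acid | O=CC(=O)O | starting material
11 | 2-hydroxy-2-[(2S,4R)-4-(tert-butyldimethylsilyloxy)-5-hydroxy-7,8-dimethoxyflavan-6-yl]acetic acid (carbinol epimers), not isolated | COc1c(OC)c(C(O)C(=O)O)c(O)c2c1O[C@H](c1ccccc1)C[C@H]2O[Si](C)(C)C(C)(C)C | intermediate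
12 | 3-hydroxybenzofuran-2(3H)-one fused at C5′–C6′ of (2S,4R)-4-(tert-butyldimethylsilyloxy)-7,8-dimethoxyflavan (C3 epimers) | OC1C(=O)Oc2c4c(c(OC)c(OC)c21)O[C@H](c1ccccc1)C[C@H]4O[Si](C)(C)C(C)(C)C | intermediate
13 | 3-methoxybenzofuran-2(3H)-one fused at C5′–C6′ of (2S,4R)-4-(tert-butyldimethylsilyloxy)-7,8-dimethoxyflavan (C3 epimers) | COC1C(=O)Oc2c4c(c(OC)c(OC)c21)O[C@H](c1ccccc1)C[C@H]4O[Si](C)(C)C(C)(C)C | intermediate
14 | 5-oxo-5-phenylpentanoic acid | O=C(O)CCCC(=O)c1ccccc1 | starting material
15 | (S)-5-hydroxy-5-phenylpentanoic acid, not isolated | O=C(O)CCC[C@H](O)c1ccccc1 | intermediate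
16 | (S)-6-phenyltetrahydro-2H-pyran-2-one | O=C1CCC[C@H](O1)c2ccccc2 | intermediate
17 | potassium (S)-5-hydroxy-5-phenylpentanoate, not isolated | [K+].[O-]C(=O)CCC[C@H](O)c1ccccc1 | intermediate
18 | triethylsilyl (S)-5-phenyl-5-(triethylsilyloxy)pentanoate | CC[Si](CC)(CC)OC(=O)CCC[C@H](O[Si](CC)(CC)CC)c1ccccc1 | intermediate
19 | 1,1-dimethoxyethene | C=C(OC)OC | starting material
20 | (S)-5-phenyl-5-(triethylsilyloxy)pentanoyl chloride, not isolated | ClC(=O)CCC[C@H](O[Si](CC)(CC)CC)c1ccccc1 | intermediate
21 | (S)-1,1-dimethoxy-7-phenyl-7-(triethylsilyloxy)hept-1-en-3-one | COC(OC)=CC(=O)CCC[C@H](O[Si](CC)(CC)CC)c1ccccc1 | intermediate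
22 | (3S)-3-methoxy-3-[(7S)-1-methoxy-3-oxo-7-phenyl-7-(triethylsilyloxy)hept-1-en-1-yl] derivative of lactone 13 (C8 quaternary, E/Z mixture at C6=C7), not isolated | CO[C@@]1(C(OC)=CC(=O)CCC[C@H](O[Si](CC)(CC)CC)c3ccccc3)C(=O)Oc2c4c(c(OC)c(OC)c21)O[C@H](c1ccccc1)C[C@H]4O[Si](C)(C)C(C)(C)C | intermediate
23 | enolised 2-[(3S)-3-phenyl-3-(triethylsilyloxy)propyl]-6-aryl-5,6-dimethoxycyclohex-4-ene-1,3-dione, aryl = (2S,4R)-4-(tert-butyldimethylsilyloxy)-5-hydroxy-7,8-dimethoxyflavan-6-yl, C8 arranged as in 29 | COC1=CC(=O)C(CC[C@H](O[Si](CC)(CC)CC)c2ccccc2)=C(O)[C@]1(OC)c1c(O)c2c(c(OC)c1OC)O[C@H](c1ccccc1)C[C@H]2O[Si](C)(C)C(C)(C)C | intermediate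
24 | C4a-phenylselanyl derivative of 23 (non-enolisable 1,3-dione, C4a epimers, open form drawn; may rest as the C8a hemiketal of the C5′ phenol) | COC1=CC(=O)C(CC[C@H](O[Si](CC)(CC)CC)c2ccccc2)([Se]c2ccccc2)C(=O)[C@]1(OC)c1c(O)c2c(c(OC)c1OC)O[C@H](c1ccccc1)C[C@H]2O[Si](C)(C)C(C)(C)C | intermediate
25 | C2 carbinol obtained from 24 by loss of the TES group, not isolated | COC1=CC(=O)C(CC[C@H](O)c2ccccc2)([Se]c2ccccc2)C(=O)[C@]1(OC)c1c(O)c2c(c(OC)c1OC)O[C@H](c1ccccc1)C[C@H]2O[Si](C)(C)C(C)(C)C | intermediate
26 | 4,4a-dihydro-4a-(phenylselanyl) derivative of 28 (double ketal at C8a closed, C4a epimers) | COC1=CC(=O)C2([Se]c5ccccc5)CC[C@@H](c3ccccc3)O[C@]23Oc2c4c(c(OC)c(OC)c2[C@]13OC)O[C@H](c1ccccc1)C[C@H]4O[Si](C)(C)C(C)(C)C | intermediate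
27 | selenoxide of 26, not isolated | COC1=CC(=O)C2([Se](=O)c5ccccc5)CC[C@@H](c3ccccc3)O[C@]23Oc2c4c(c(OC)c(OC)c2[C@]13OC)O[C@H](c1ccccc1)C[C@H]4O[Si](C)(C)C(C)(C)C | intermediate
28 | 4′-O-(tert-butyldimethylsilyl)-6″-demethoxyneocalycopterone | COC1=CC(=O)C2=CC[C@@H](c3ccccc3)O[C@]23Oc2c4c(c(OC)c(OC)c2[C@]13OC)O[C@H](c1ccccc1)C[C@H]4O[Si](C)(C)C(C)(C)C | intermediate
29 | 6″-demethoxyneocalycopterone (2S,8S,8aS,2′S,4′R) | COC1=CC(=O)C2=CC[C@@H](c3ccccc3)O[C@]23Oc2c4c(c(OC)c(OC)c2[C@]13OC)O[C@H](c1ccccc1)C[C@H]4O | target

Total step count: 15 (lower half steps 1–7, upper fragment steps 8–10, union step 11, endgame steps 12–15).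
Longest linear sequence: 12 steps (1–7, then 11–15).

Steps most likely to fail

1. Step 11 (bears the label "Proposed new method:").
- What may go wrong:
  - The hindered tertiary enolate may add too slowly or only reversibly to the deactivated ketene-acetal carbon.
  - The ion pair may discriminate the two enolate faces poorly.
  - Ring closure may stall while the alkene isomers equilibrate.
- Fallback, from 18 and 13, back at 23:
  - 18 is taken to acid chloride 20 as in step 10 and quenched with N,O-dimethylhydroxylamine and pyridine. This gives the Weinreb amide (S)-N-methoxy-N-methyl-5-phenyl-5-(triethylsilyloxy)pentanamide F1.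
  - Lithium methoxyacetylide, generated from chloroacetaldehyde dimethyl acetal and LiNEt2, converts it by Weinreb ketone synthesis into the alkynone (S)-1-methoxy-7-phenyl-7-(triethylsilyloxy)hept-1-yn-3-one F2.
  - Base- or amine-catalysed conjugate addition of 13 to this alkynone follows. This is a known reaction type for benzofuranone and β-dicarbonyl donors; it needs no leaving group and meets an unhindered sp carbon.
  - It should deliver 22, which is now isolated and freed of its C8 epimer by chromatography.
  - 22 is closed to 23 with KOtBu in a separate Dieckmann step.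

2. Step 13.
- What may go wrong:
  - Ketalisation at a ketone flanked by two quaternary carbons may be slow.
  - Prolonged acid then invites ionisation at C4′, loss of the selenium group, exchange of the C7 methoxy group by the phenol, or retro-Claisen opening of the non-enolisable dione.
- Fallback, from 24, back at 28 (the order of events is reversed):
  - 24 is oxidised with mCPBA at −78 °C to the open-chain selenoxide F3.
  - On warming, F3 undergoes syn-elimination toward C4 to give the 2-alkylidene-1,3-dione F4. This is the known outcome for 2-alkyl-2-seleno-β-dicarbonyl compounds.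
  - Buffered HF·pyridine frees the alkylidene carbinol F5.
  - PPTS with 3 Å sieves then closes both ketal bonds at a C8a ketone that now has an sp2 neighbour and is less crowded.
  - The alkene isomers should interconvert through reversible conjugate addition, and only the one that holds the chain on the C8a side is captured, giving 28 directly.

3. Step 3.
- What may go wrong: the activated, very electron-rich benzylic alcohol may ionise, with elimination to the flav-3-ene and incomplete inversion.
- Fallback, from 5, back at 7:
  - Dess–Martin oxidation returns flavanone 4.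
  - A reagent-controlled Corey–Bakshi–Shibata reduction, (S)-Me-CBS with BH3·SMe2, treats the aryl side as the large group. It should therefore deliver the 4′R alcohol 7 against the substrate's cis preference, without any leaving group at C4′.

Further compounds
F1 | step 11 | (S)-N-methoxy-N-methyl-5-phenyl-5-(triethylsilyloxy)pentanamide | CON(C)C(=O)CCC[C@H](O[Si](CC)(CC)CC)c1ccccc1
F2 | step 11 | (S)-1-methoxy-7-phenyl-7-(triethylsilyloxy)hept-1-yn-3-one | COC#CC(=O)CCC[C@H](O[Si](CC)(CC)CC)c1ccccc1
F3 | step 13 | selenoxide of 24 (open chain) | COC1=CC(=O)C(CC[C@H](O[Si](CC)(CC)CC)c2ccccc2)([Se](=O)c2ccccc2)C(=O)[C@]1(OC)c1c(O)c2c(c(OC)c1OC)O[C@H](c1ccccc1)C[C@H]2O[Si](C)(C)C(C)(C)C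
F4 | step 13 | 2-alkylidene-1,3-dione with C4=C4a in place (E/Z mixture), TES and TBS retained | COC1=CC(=O)C(=CC[C@H](O[Si](CC)(CC)CC)c2ccccc2)C(=O)[C@]1(OC)c1c(O)c2c(c(OC)c1OC)O[C@H](c1ccccc1)C[C@H]2O[Si](C)(C)C(C)(C)C
F5 | step 13 | alkylidene carbinol (F4 without the TES group) | COC1=CC(=O)C(=CC[C@H](O)c2ccccc2)C(=O)[C@]1(OC)c1c(O)c2c(c(OC)c1OC)O[C@H](c1ccccc1)C[C@H]2O[Si](C)(C)C(C)(C)C
F0 | step 3 | none | none
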